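**Slow tail.** The slow fall of c(complex with one exchanged) after its peak in oak is what I read first. A tail that slow suggests a flask short of reagent, and time may not be what it lacks.

| flask | starting complex | incoming ligand | remark | time |
|---|---|---|---|---|
| oak | 13 mM | 2 equiv | run made earlier |  |
| teal | 20 mM | 2.00 equiv |  | 10 d |
| ochre | 20 mM | 2.50 equiv |  | 10 d |
| amber | 20 mM | 3.00 equiv |  | 10 d |

- oak (time / d: complex with one exchanged / %, complex with three exchanged / %): 0.625: 36.1, 5.9; 1.25: 37.1, 9.9; 2.00: 34.3, 10.1; 3.00: 28.4, 5.9; 4.00: 26.3, 3.2

(each reading ± 1 percentage point)

* how much complex with one exchanged is there at the end, in percent of the starting complex charged: for each flask in turn (teal, ochre, amber)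

**Ligand price.** A complex that stays at one exchanged holds one incoming ligand, while one that has moved on holds more. I replace those mixed fates by their mean. I take oak's last reading, 26.3% at 4.00 d, as its end, and I suppose its whole 2 equiv taken up and its starting complex gone. Subtracting the one-exchanged share from the charge and dividing by the share moved on gives 2.36. This is the ligand price: the mean incoming ligand taken up per complex past one exchanged, a value read from one scattered reading under those suppositions.

**Two neighbours.** Teal and ochre look nearly the same, yet they stand on either side of the price. Teal's 2.00 equiv is less than the price, so I treat incoming ligand as the limiting reagent there. If the steps are bimolecular, their pace at equal equivalents scales with concentration, so teal's 10 d counts as 15.4 d on oak's clock, longer than oak's 4.00 d. Ochre's charge exceeds the price by 0.143 and amber's by 0.643, and that surplus can go on taking up the one-exchanged complex. So I commit to teal near 26.3%, ochre well below it, and amber lower still.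

**The forecast.** It says 20%, 23% and 25% for teal, ochre and amber, rising with the charge: “Extra ligand probably sustains exchange for longer”. My reckoning falls with the charge instead.

**Flask result.** Teal, ochre and amber end at 18.9%, 5.67% and 0.497% of complex with one exchanged.

    complex with two exchanged → decomposed reagent (k = 0.0670 h⁻¹)
    complex with one exchanged + incoming ligand → leaving ligand + complex with two exchanged (k = 2.30 L mol⁻¹ h⁻¹)
    leaving ligand + complex with three exchanged → side product (k = 2.20 L mol⁻¹ h⁻¹)
    starting complex → decomposition product (k = 7.90 × 10⁻⁵ h⁻¹)
    starting complex + incoming ligand → leaving ligand + complex with one exchanged (k = 2.40 L mol⁻¹ h⁻¹)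
    complex with two exchanged + incoming ligand → leaving ligand + complex with three exchanged (k = 4.80 L mol⁻¹ h⁻¹)

**Price paid.** Reckoned the same way at 10 d, with the starting complex left out of the share moved on, teal's price is 2.40 and ochre's is 2.50, higher than teal's and above my 2.36. Ochre still has 4.6% of its charge of incoming ligand left, against 0.84% in teal. Complex with two exchanged also turns into decomposed reagent, and that step is part of the reason for ochre's low end of complex with one exchanged: with the step removed, ochre ends at 14.2% instead of 5.67%.

The readings were generated by integration on assumed constants; the scatter is artificial.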